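**Plan**
- Numbering: carotenoid numbers are used. The oxygen-bridged end group is C1–C8 with methyls C16–C18, the butenolide is C9, C10, C11 and carbonyl C19, the chain runs C12–C15 and C15'–C7', and the acetylenic ring is C1'–C6'.
- Retrosynthesis: the silyl ethers are cut first, then O–C8 of the dihydrofuran (back to the 5,6-epoxide, a vinyl oxirane). Next come C8–C9 (Suzuki), the lactone bonds O–C11 and C10–C11 (alkynylation–lactonisation), C15=C15' (Horner–Wadsworth–Emmons), and C6'–C7' and C6–C7 (both from one enol triflate).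
- Forward: actinol gives one enol triflate for both rings. It is carried to an epoxy alkenylboronate and, by Sonogashira coupling and olefination, to a polyenyne. The polyenyne is closed to the Z-ylidene bromobutenolide and joined to the boronate; the 2,5-dihydrofuran is then made from the oxirane, and desilylation ends the route.
- Enabling feature: the oxirane C5–C6–O sits on C6, which is joined through C7=C8 to the butenolide C9=C10 and the polyene. Heterolysis of C6–O therefore gives a cation shared by C6, C7 and C8, and the oxygen that stays on C5 is 1,3 to C8 and can close the ring O–C5–C6=C7–C8.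
- Stereochemistry: C3 and C3' come from (4R,6R)-actinol, C5 (and C6) from Sharpless epoxidation with D-(−)-diethyl tartrate, and C8 from the suprafacial 1,3-shift of oxygen in the ring expansion. Alkene geometries come from an E enynol, E-selective olefinations, stereoretentive couplings and anti oxymetalation (11Z).

Key step: step 15

Remark: (4R,6R)-actinol and (2E)-3-methylpent-2-en-4-yn-1-ol are taken as purchasable; because the furanoxide can re-ionise at C8 under acid, C8 is treated as a kinetically set centre.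

Step 1
Reactants: 1 (4R,6R)-actinol
Product: 2 (4R,6R)-2,2,6-trimethyl-4-(triethylsilyloxy)cyclohexan-1-one
Conditions: Et3SiCl, imidazole, DMF, 0 °C → rt
Reagents that add atoms: chlorotriethylsilane, CC[Si](CC)(CC)Cl
Why: Imidazole-promoted silylation of the secondary alcohol touches no stereocentre, and the triethylsilyl ether should survive the basic, reductive and mildly acidic steps up to the final fluoride cleavage.

Step 2
Reactants: 2 silyl ether ketone
Product: 4 (4R)-2,6,6-trimethyl-4-(triethylsilyloxy)cyclohex-1-en-1-yl trifluoromethanesulfonate, via lithium enolate 3 (not isolated)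
Conditions: LiN(iPr)2, THF, −78 → 0 °C; then PhNTf2, 0 °C → rt
Reagents that add atoms: N-phenylbis(trifluoromethanesulfonimide), O=S(=O)(N(c1ccccc1)S(=O)(=O)C(F)(F)F)C(F)(F)F; lithium diisopropylamide (lithium, carried only into 3), [Li+].CC(C)[N-]C(C)C
Why: The ketone has a single enolisable position (the other α-carbon is quaternary), so one tetrasubstituted enolate forms and is O-sulfonylated (enol triflate formation); the methyl-bearing stereocentre is erased on purpose and the carbinol centre is untouched.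

Step 3
Reactants: 4 enol triflate
Product: 5 methyl (4R)-2,6,6-trimethyl-4-(triethylsilyloxy)cyclohex-1-ene-1-carboxylate
Conditions: Pd(OAc)2 (cat.), PPh3, CO (1 atm), Et3N, MeOH/DMF, 60 °C
Reagents that add atoms: carbon monoxide, [C-]#[O+]; methanol, CO
Why: Palladium-catalysed alkoxycarbonylation of the enol triflate (oxidative addition, CO insertion, methanolysis) puts C7 on C6, carbon monoxide being small enough for this hindered tetrasubstituted position.

Step 4
Reactants: 5 methyl ester
Product: 6 [(4R)-2,6,6-trimethyl-4-(triethylsilyloxy)cyclohex-1-en-1-yl]methanol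
Conditions: iBu2AlH, CH2Cl2, −78 → 0 °C; aqueous potassium sodium tartrate (KNaC4H4O6)
Reagents that add atoms: none
Why: 1,2-Reduction of the conjugated ester with iBu2AlH gives the primary allylic alcohol needed to direct the epoxidation, while the silyl ether and the tetrasubstituted alkene are inert.

Step 5
Reactants: 6 allylic alcohol
Product: 7 [(1R,4S,6R)-2,2,6-trimethyl-4-(triethylsilyloxy)-7-oxabicyclo[4.1.0]heptan-1-yl]methanol
Conditions: Ti(OiPr)4 (cat.), D-(−)-diethyl tartrate, tBuOOH, 4 Å molecular sieves, CH2Cl2, −20 °C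
Reagents that add atoms: tert-butyl hydroperoxide, CC(C)(C)OO
Why: Katsuki–Sharpless asymmetric epoxidation of the primary allylic alcohol: with D-(−)-diethyl tartrate the oxygen should be delivered to the face of C5=C6 anti to the C3 silyloxy group, which sets C5 (R) and C6 together as the cis-fused oxirane under reagent control.

Step 6
Reactants: 7 epoxy alcohol
Product: 8 (1S,4S,6R)-2,2,6-trimethyl-4-(triethylsilyloxy)-7-oxabicyclo[4.1.0]heptane-1-carbaldehyde
Conditions: SO3·pyridine, DMSO, iPr2NEt, CH2Cl2, 0 °C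
Reagents that add atoms: none
Why: Parikh–Doering oxidation converts the primary alcohol to the aldehyde under non-acidic conditions that spare oxirane and silyl ether, and the quaternary α-carbon cannot epimerise.

Step 7
Reactants: 8 epoxy aldehyde
Product: 9 4,4,5,5-tetramethyl-2-[(E)-2-[(1S,4S,6R)-2,2,6-trimethyl-4-(triethylsilyloxy)-7-oxabicyclo[4.1.0]heptan-1-yl]ethenyl]-1,3,2-dioxaborolane
Conditions: CrCl2, Cl2CHBpin, LiI, THF, rt
Reagents that add atoms: 2-(dichloromethyl)-4,4,5,5-tetramethyl-1,3,2-dioxaborolane, CC1(C)OB(C(Cl)Cl)OC1(C)C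
Why: Takai–Utimoto-type chromium-mediated boryl olefination: the geminal dichromium species from the diiodomethylboronate formed in the flask adds to the aldehyde and eliminates with the two large groups anti, which should give the E-alkenylboronate carrying C8.

Step 8
Reactants: 10 (2E)-3-methylpent-2-en-4-yn-1-ol
Product: 12 (2E,4E)-5-methylhepta-2,4-dien-6-ynal, via enynal 11 (not isolated)
Conditions: MnO2, CH2Cl2, rt; filtration; then Ph3P=CHCHO, 40 °C
Reagents that add atoms: (triphenylphosphoranylidene)acetaldehyde, O=CC=P(c1ccccc1)(c1ccccc1)c1ccccc1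
Why: Allylic oxidation with MnO2 followed by a Wittig reaction with the stabilised formyl ylide adds C14' and C15' with E selectivity, leaves the existing E bond untouched, and spares isolation of the volatile enynal.

Step 9
Reactants: 4 enol triflate; 12 dienynal
Product: 13 (2E,4E)-5-methyl-7-[(4R)-2,6,6-trimethyl-4-(triethylsilyloxy)cyclohex-1-en-1-yl]hepta-2,4-dien-6-ynal
Conditions: Pd(PPh3)4 (cat.), CuI (cat.), Et3N, DMF, rt → 50 °C
Reagents that add atoms: none
Why: Sonogashira coupling of the enol triflate with the terminal alkyne forms the C6'–C7' bond, hindered cyclohexenyl triflates of this type being standard partners for alkynes, and the aldehyde and E,E-diene are spectators.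

Step 10
Reactants: 10 (2E)-3-methylpent-2-en-4-yn-1-ol
Product: 15 diethyl [(2E)-3-methylpent-2-en-4-yn-1-yl]phosphonate, via allylic bromide 14 (not isolated)
Conditions: PBr3, Et2O, 0 °C; concentration; then P(OEt)3, 110 °C
Reagents that add atoms: triethyl phosphite, CCOP(OCC)OCC; phosphorus tribromide (bromine, carried only into 14), BrP(Br)Br
Why: SN2 bromination of the primary allylic alcohol keeps the E geometry, and the unstable bromide is converted without isolation into the phosphonate by a Michaelis–Arbuzov reaction.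

Step 11
Reactants: 13 acetylenic dienal; 15 phosphonate
Product: 17 triethyl{[(1R)-4-[(3E,5E,7E,9E)-3,10-dimethyldodeca-3,5,7,9-tetraene-1,11-diyn-1-yl]-3,5,5-trimethylcyclohex-3-en-1-yl]oxy}silane, via sodium phosphonate carbanion 16 (not isolated)
Conditions: NaN(SiMe3)2, THF, −78 °C; then 13, −78 → 0 °C
Reagents that add atoms: sodium hexamethyldisilazide (sodium, carried only into 16), [Na+].C[Si](C)(C)[N-][Si](C)(C)C
Why: Horner–Wadsworth–Emmons olefination with the allylic phosphonate anion should form C15=C15' with E selectivity, so no iodine equilibration is needed that would also isomerise the 9' and 13 double bonds next to the alkynes; the phosphorus-stabilised carbanion is far less basic than an acetylide, so the terminal alkyne stays protonated.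

Step 12
Reactants: 18 propiolic acid
Product: 19 (2E)-2,3-dibromoprop-2-enoic acid
Conditions: Br2, CHCl3, 0 °C → rt, dark
Reagents that add atoms: bromine, BrBr
Why: Anti addition of bromine to the alkyne gives the E-dibromide, in which the β-bromine is cis to the carboxyl group as the later lactonisation requires.

Step 13
Reactants: 17 polyenyne; 19 dibromoacrylic acid
Product: 21 (5Z)-3-bromo-5-[(2E,4E,6E,8E)-2,9-dimethyl-11-[(4R)-2,6,6-trimethyl-4-(triethylsilyloxy)cyclohex-1-en-1-yl]undeca-2,4,6,8-tetraen-10-yn-1-ylidene]furan-2(5H)-one, via bromo enynoic acid 20 (not isolated)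
Conditions: Pd(PPh3)4 (cat.), CuI (cat.), Et3N, MeCN, rt, dark, degassed
Reagents that add atoms: none
Why: Tandem Sonogashira coupling–lactonisation of a cis-β-haloacrylic acid: oxidative addition should occur at the more electrophilic β-C–Br bond, and the carboxylate of 20 then adds anti across the metal-activated alkyne in the 5-exo-dig mode, giving the Z-ylidene lactone and leaving the α-bromine as the handle for C8.

Step 14
Reactants: 21 bromobutenolide; 9 alkenylboronate
Product: 22 (5Z)-3-[(E)-2-[(1S,4S,6R)-2,2,6-trimethyl-4-(triethylsilyloxy)-7-oxabicyclo[4.1.0]heptan-1-yl]ethenyl]-5-[(2E,4E,6E,8E)-2,9-dimethyl-11-[(4R)-2,6,6-trimethyl-4-(triethylsilyloxy)cyclohex-1-en-1-yl]undeca-2,4,6,8-tetraen-10-yn-1-ylidene]furan-2(5H)-one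
Conditions: Pd(PPh3)4 (cat.), TlOEt, THF/H2O 3:1, rt, dark
Reagents that add atoms: none
Why: Suzuki–Miyaura coupling of the α-bromobutenolide with the E-alkenylboronate forms C8–C9 with retention of both alkene geometries, the thallium base making transmetalation fast at room temperature so that lactone, oxirane and polyene are exposed only briefly.

Step 15
Reactants: 22 bis(triethylsilyl) ether of the 5,6-epoxide (pyrrhoxanthinol)
Product: 23 (5Z)-3-[(2R,6S,7aR)-4,4,7a-trimethyl-6-(triethylsilyloxy)-2,4,5,6,7,7a-hexahydro-1-benzofuran-2-yl]-5-[(2E,4E,6E,8E)-2,9-dimethyl-11-[(4R)-2,6,6-trimethyl-4-(triethylsilyloxy)cyclohex-1-en-1-yl]undeca-2,4,6,8-tetraen-10-yn-1-ylidene]furan-2(5H)-one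
Conditions: camphorsulfonic acid (5 mol %), CH2Cl2 (dry, degassed), −40 → −10 °C, dark, argon; Et3N quench
Reagents that add atoms: none
Why: Protonation of the oxirane oxygen and heterolysis of the tertiary, allylic C6–O bond give a hydroxy cation delocalised over C6–C7–C8 and onward into the C9=C10 butenolide and the polyene; the C5 hydroxyl then closes on C8 while the double bond moves to C6=C7, so the three-membered ring C5–C6–O grows to the five-membered ring O–C5–C6=C7–C8 with release of the oxirane strain. The closest known reaction type is the acid-induced 5,6-epoxide to 5,8-furanoxide rearrangement of carotenoid epoxides, a vinyl oxirane to 2,5-dihydrofuran ring expansion. The dihydrofuran closes by attack of oxygen on the terminus of an allyl cation (formally 5-endo, feasible here because C8 is cationic and can twist towards the oxygen). C5 keeps its R configuration because its C–O bond is never broken; C8 should be set by the oxygen staying on the face of the C6–C7–C8 unit from which it left (a swing to the other face would force ring carbon C4 through the plane of the cation), so that with the 7E geometry C9 ends trans to the C5 methyl, which is 8R. The step needs closure at C8 in preference to a 1,2-shift at C6, to attack of the C3 oxygen on C6, and to later epimerisation of C8 by re-ionisation. The extended π-system at C8, the silyl cap on O3 and the use of catalytic acid at low temperature in a non-nucleophilic solvent with early quench are meant to secure this.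

Step 16
Reactants: 23 bis(triethylsilyl) ether of the furanoxide
Product: 24 target, (3S,5R,8R,3'R)-furanoxide diol
Conditions: Bu4NF/AcOH (1:1), THF, 0 °C → rt, dark
Reagents that add atoms: none
Why: Fluoride cleavage of both triethylsilyl ethers, buffered with acetic acid so that neither the base-sensitive butenolide nor the acid-sensitive allylic C8–O bond is endangered, should give the diol without touching any stereocentre.

**Compound list**
1 | (4R,6R)-4-hydroxy-2,2,6-trimethylcyclohexan-1-one (actinol) | C[C@H]1C(=O)C(C)(C)C[C@H](O)C1 | starting material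
2 | (4R,6R)-2,2,6-trimethyl-4-(triethylsilyloxy)cyclohexan-1-one | C[C@H]1C(=O)C(C)(C)C[C@H](O[Si](CC)(CC)CC)C1 | intermediate
3 | lithium (4R)-2,6,6-trimethyl-4-(triethylsilyloxy)cyclohex-1-en-1-olate | CC1=C([O-])C(C)(C)C[C@H](O[Si](CC)(CC)CC)C1.[Li+] | intermediate
4 | (4R)-2,6,6-trimethyl-4-(triethylsilyloxy)cyclohex-1-en-1-yl trifluoromethanesulfonate | CC1=C(OS(=O)(=O)C(F)(F)F)C(C)(C)C[C@H](O[Si](CC)(CC)CC)C1 | intermediate
5 | methyl (4R)-2,6,6-trimethyl-4-(triethylsilyloxy)cyclohex-1-ene-1-carboxylate | CC1=C(C(=O)OC)C(C)(C)C[C@H](O[Si](CC)(CC)CC)C1 | intermediate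
6 | [(4R)-2,6,6-trimethyl-4-(triethylsilyloxy)cyclohex-1-en-1-yl]methanol | CC1=C(CO)C(C)(C)C[C@H](O[Si](CC)(CC)CC)C1 | intermediate
7 | [(1R,4S,6R)-2,2,6-trimethyl-4-(triethylsilyloxy)-7-oxabicyclo[4.1.0]heptan-1-yl]methanol | OC[C@]12C(C)(C)C[C@H](O[Si](CC)(CC)CC)C[C@@]1(C)O2 | intermediate
8 | (1S,4S,6R)-2,2,6-trimethyl-4-(triethylsilyloxy)-7-oxabicyclo[4.1.0]heptane-1-carbaldehyde | O=C[C@]12C(C)(C)C[C@H](O[Si](CC)(CC)CC)C[C@@]1(C)O2 | intermediate
9 | 4,4,5,5-tetramethyl-2-[(E)-2-[(1S,4S,6R)-2,2,6-trimethyl-4-(triethylsilyloxy)-7-oxabicyclo[4.1.0]heptan-1-yl]ethenyl]-1,3,2-dioxaborolane | CC1(C)OB(/C=C/[C@]23C(C)(C)C[C@H](O[Si](CC)(CC)CC)C[C@@]2(C)O3)OC1(C)C | intermediate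
10 | (2E)-3-methylpent-2-en-4-yn-1-ol | C#C/C(C)=C/CO | starting material
11 | (2E)-3-methylpent-2-en-4-ynal | C#C/C(C)=C/C=O | intermediate
12 | (2E,4E)-5-methylhepta-2,4-dien-6-ynal | C#C/C(C)=C/C=C/C=O | intermediate
13 | (2E,4E)-5-methyl-7-[(4R)-2,6,6-trimethyl-4-(triethylsilyloxy)cyclohex-1-en-1-yl]hepta-2,4-dien-6-ynal | CC1=C(C#C/C(C)=C/C=C/C=O)C(C)(C)C[C@H](O[Si](CC)(CC)CC)C1 | intermediate
14 | (3E)-5-bromo-3-methylpent-3-en-1-yne | C#C/C(C)=C/CBr | intermediate
15 | diethyl [(2E)-3-methylpent-2-en-4-yn-1-yl]phosphonate | C#C/C(C)=C/CP(=O)(OCC)OCC | intermediate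
16 | sodium salt of the α-carbanion of diethyl [(2E)-3-methylpent-2-en-4-yn-1-yl]phosphonate | C#C/C(C)=C/[CH-]P(=O)(OCC)OCC.[Na+] | intermediate
17 | triethyl{[(1R)-4-[(3E,5E,7E,9E)-3,10-dimethyldodeca-3,5,7,9-tetraene-1,11-diyn-1-yl]-3,5,5-trimethylcyclohex-3-en-1-yl]oxy}silane | CC1=C(C#C/C(C)=C/C=C/C=C/C=C(C)/C#C)C(C)(C)C[C@H](O[Si](CC)(CC)CC)C1 | intermediate
18 | prop-2-ynoic acid (propiolic acid) | C#CC(=O)O | starting material
19 | (2E)-2,3-dibromoprop-2-enoic acid | OC(=O)/C(Br)=C\Br | intermediate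
20 | (2E,6E,8E,10E,12E)-2-bromo-6,13-dimethyl-15-[(4R)-2,6,6-trimethyl-4-(triethylsilyloxy)cyclohex-1-en-1-yl]pentadeca-2,6,8,10,12-pentaene-4,14-diynoic acid | CC1=C(C#C/C(C)=C/C=C/C=C/C=C(C)/C#C/C=C(Br)\C(=O)O)C(C)(C)C[C@H](O[Si](CC)(CC)CC)C1 | intermediate
21 | (5Z)-3-bromo-5-[(2E,4E,6E,8E)-2,9-dimethyl-11-[(4R)-2,6,6-trimethyl-4-(triethylsilyloxy)cyclohex-1-en-1-yl]undeca-2,4,6,8-tetraen-10-yn-1-ylidene]furan-2(5H)-one | CC1=C(C#C/C(C)=C/C=C/C=C/C=C(C)/C=C2/C=C(Br)C(=O)O2)C(C)(C)C[C@H](O[Si](CC)(CC)CC)C1 | intermediate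
22 | (5Z)-3-[(E)-2-[(1S,4S,6R)-2,2,6-trimethyl-4-(triethylsilyloxy)-7-oxabicyclo[4.1.0]heptan-1-yl]ethenyl]-5-[(2E,4E,6E,8E)-2,9-dimethyl-11-[(4R)-2,6,6-trimethyl-4-(triethylsilyloxy)cyclohex-1-en-1-yl]undeca-2,4,6,8-tetraen-10-yn-1-ylidene]furan-2(5H)-one | CC1=C(C#C/C(C)=C/C=C/C=C/C=C(C)/C=C2/C=C(/C=C/[C@]34C(C)(C)C[C@H](O[Si](CC)(CC)CC)C[C@@]3(C)O4)C(=O)O2)C(C)(C)C[C@H](O[Si](CC)(CC)CC)C1 | intermediate
23 | (5Z)-3-[(2R,6S,7aR)-4,4,7a-trimethyl-6-(triethylsilyloxy)-2,4,5,6,7,7a-hexahydro-1-benzofuran-2-yl]-5-[(2E,4E,6E,8E)-2,9-dimethyl-11-[(4R)-2,6,6-trimethyl-4-(triethylsilyloxy)cyclohex-1-en-1-yl]undeca-2,4,6,8-tetraen-10-yn-1-ylidene]furan-2(5H)-one | CC1=C(C#C/C(C)=C/C=C/C=C/C=C(C)/C=C2/C=C([C@H]3C=C4C(C)(C)C[C@H](O[Si](CC)(CC)CC)C[C@@]4(C)O3)C(=O)O2)C(C)(C)C[C@H](O[Si](CC)(CC)CC)C1 | intermediate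
24 | (5Z)-3-[(2R,6S,7aR)-6-hydroxy-4,4,7a-trimethyl-2,4,5,6,7,7a-hexahydro-1-benzofuran-2-yl]-5-[(2E,4E,6E,8E)-11-[(4R)-4-hydroxy-2,6,6-trimethylcyclohex-1-en-1-yl]-2,9-dimethylundeca-2,4,6,8-tetraen-10-yn-1-ylidene]furan-2(5H)-one | CC1=C(C#C/C(C)=C/C=C/C=C/C=C(C)/C=C2/C=C([C@H]3C=C4C(C)(C)C[C@H](O)C[C@@]4(C)O3)C(=O)O2)C(C)(C)C[C@H](O)C1 | target

**Step count and risks**
Total step count: 16. Longest linear sequence: 10 steps (steps 1, 2, 3, 4, 5, 6, 7, 14, 15, 16).

Steps most likely to fail:

Step 15: poor facial selectivity in the closure at C8, or loss of it when the allylic C8–O bond re-ionises under the acid. The fallback fixes C8 by addition to a ring oxocarbenium ion instead of by the 1,3-shift, and sets out from aldehyde 8. A Wittig reaction with Ph3P=CHOMe gives the (2-methoxyvinyl)oxirane F1. Catalytic pyridinium tosylate in CH2Cl2 expands this (the enol ether oxygen stabilises the C8 cation) to the 8-methoxy dihydrofuran acetal F2, whose C8 configuration does not matter. Ionisation with Me3SiI in the presence of methyl propiolate is a β-iodo Morita–Baylis–Hillman-type addition of the silyl β-iodoallenoate to the oxocarbenium ion; attack anti to the pseudoaxial C5 methyl should give the Z-β-iodoacrylate F3 with the 8R configuration. Me3SnOH frees the iodoacrylic acid F4, and tandem Sonogashira coupling–lactonisation of F4 with polyenyne 17 under the conditions of step 13 comes back to the route at 23.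

Step 13: ring closure in the 6-endo mode to a pyranone, coupling at the α-bromide, or oxidative dimerisation of the polyenyne. The fallback separates coupling from ring closure and closes the lactone last with a silver salt, setting out from acid 19. Esterification (MeOH, cat. H2SO4) gives methyl (2E)-2,3-dibromoprop-2-enoate F5. Sonogashira coupling with 17 at the β-bromide gives the bromo enynoate F6, and Suzuki coupling with boronate 9 under the conditions of step 14 gives the fully assembled enynoate F7. Me3SnOH gives the enynoic acid F8, and AgNO3 (cat.) in acetone, which favours 5-exo-dig closure to Z-ylidenebutenolides, comes back to the route at 22.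

Step 14: base-induced opening of the lactone, protodeboronation of 9, or sluggish oxidative addition at the α-bromide. The fallback is a base-free Stille coupling and sets out from aldehyde 8. Chromium-mediated stannyl olefination (Bu3SnCHBr2, CrCl2, LiI, THF) gives the E-alkenylstannane F9, and coupling of F9 with bromide 21 (Pd2(dba)3, AsPh3, NMP, rt) comes back to the route at 22.

Further compounds
F1 | step 15 | (1S,4S,6R)-1-[(E)-2-methoxyethenyl]-2,2,6-trimethyl-4-(triethylsilyloxy)-7-oxabicyclo[4.1.0]heptane | CO/C=C/[C@]12C(C)(C)C[C@H](O[Si](CC)(CC)CC)C[C@@]1(C)O2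
F2 | step 15 | (6S,7aR)-2-methoxy-4,4,7a-trimethyl-6-(triethylsilyloxy)-2,4,5,6,7,7a-hexahydro-1-benzofuran (either configuration at C2) | COC1C=C2C(C)(C)C[C@H](O[Si](CC)(CC)CC)C[C@@]2(C)O1
F3 | step 15 | methyl (2Z)-3-iodo-2-[(2R,6S,7aR)-4,4,7a-trimethyl-6-(triethylsilyloxy)-2,4,5,6,7,7a-hexahydro-1-benzofuran-2-yl]prop-2-enoate | COC(=O)/C(=C\I)[C@H]1C=C2C(C)(C)C[C@H](O[Si](CC)(CC)CC)C[C@@]2(C)O1
F4 | step 15 | (2Z)-3-iodo-2-[(2R,6S,7aR)-4,4,7a-trimethyl-6-(triethylsilyloxy)-2,4,5,6,7,7a-hexahydro-1-benzofuran-2-yl]prop-2-enoic acid | OC(=O)/C(=C\I)[C@H]1C=C2C(C)(C)C[C@H](O[Si](CC)(CC)CC)C[C@@]2(C)O1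
F5 | step 13 | methyl (2E)-2,3-dibromoprop-2-enoate | COC(=O)/C(Br)=C\Br
F6 | step 13 | methyl (2E,6E,8E,10E,12E)-2-bromo-6,13-dimethyl-15-[(4R)-2,6,6-trimethyl-4-(triethylsilyloxy)cyclohex-1-en-1-yl]pentadeca-2,6,8,10,12-pentaene-4,14-diynoate | CC1=C(C#C/C(C)=C/C=C/C=C/C=C(C)/C#C/C=C(Br)\C(=O)OC)C(C)(C)C[C@H](O[Si](CC)(CC)CC)C1
F7 | step 13 | methyl (2Z,6E,8E,10E,12E)-6,13-dimethyl-2-[(E)-2-[(1S,4S,6R)-2,2,6-trimethyl-4-(triethylsilyloxy)-7-oxabicyclo[4.1.0]heptan-1-yl]ethenyl]-15-[(4R)-2,6,6-trimethyl-4-(triethylsilyloxy)cyclohex-1-en-1-yl]pentadeca-2,6,8,10,12-pentaene-4,14-diynoate | CC1=C(C#C/C(C)=C/C=C/C=C/C=C(C)/C#C/C=C(/C=C/[C@]23C(C)(C)C[C@H](O[Si](CC)(CC)CC)C[C@@]2(C)O3)C(=O)OC)C(C)(C)C[C@H](O[Si](CC)(CC)CC)C1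
F8 | step 13 | (2Z,6E,8E,10E,12E)-6,13-dimethyl-2-[(E)-2-[(1S,4S,6R)-2,2,6-trimethyl-4-(triethylsilyloxy)-7-oxabicyclo[4.1.0]heptan-1-yl]ethenyl]-15-[(4R)-2,6,6-trimethyl-4-(triethylsilyloxy)cyclohex-1-en-1-yl]pentadeca-2,6,8,10,12-pentaene-4,14-diynoic acid | CC1=C(C#C/C(C)=C/C=C/C=C/C=C(C)/C#C/C=C(/C=C/[C@]23C(C)(C)C[C@H](O[Si](CC)(CC)CC)C[C@@]2(C)O3)C(=O)O)C(C)(C)C[C@H](O[Si](CC)(CC)CC)C1
F9 | step 14 | tributyl[(E)-2-[(1S,4S,6R)-2,2,6-trimethyl-4-(triethylsilyloxy)-7-oxabicyclo[4.1.0]heptan-1-yl]ethenyl]stannane | CCCC[Sn](CCCC)(CCCC)/C=C/[C@]12C(C)(C)C[C@H](O[Si](CC)(CC)CC)C[C@@]1(C)O2
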